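I decided to compare these flasks through one dimensionless number, not through their curves.

| flask | substrate | coupling partner | initiator | temperature | remark | time |
|---|---|---|---|---|---|---|
| red | 0.27 M | 1.2 equiv | 0.56 mol% | 65 °C | run made earlier |  |
| blue | 0.60 M | 1.2 equiv | 0.56 mol% | 90 °C | run made earlier |  |
| teal | 0.40 M | 1.2 equiv | 1.1 mol% | 65 °C | run made earlier |  |
| dusk | 0.40 M | 1.20 equiv | 0.56 mol% | 110 °C |  | 6.0 h |
| midnight | 0.40 M | 1.20 equiv | 0.56 mol% | 90 °C |  | 6.0 h |
| noon | 0.40 M | 1.20 equiv | 0.56 mol% | 95 °C |  | 6.0 h |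
| dawn | 0.40 M | 1.20 equiv | 0.56 mol% | 70 °C |  | 6.0 h |

| run | time / h | target / % |
|---|---|---|
| red | 6.00 | 1.6 |
| red | 12.0 | 2.4 |
| red | 20.0 | 6.0 |
| red | 25.0 | 6.1 |
| red | 30.0 | 8.5 |
| red | 40.0 | 10.1 |
| blue | 2.00 | 11.7 |
| blue | 4.00 | 22.1 |
| blue | 5.00 | 26.8 |
| blue | 6.00 | 31.1 |
| blue | 8.00 | 38.7 |
| blue | 10.0 | 44.9 |
| teal | 2.50 | 0.8 |
| teal | 5.00 | 1.5 |
| teal | 10.0 | 4.3 |
| teal | 20.0 | 9.0 |
| teal | 40.0 | 17.1 |

(standard deviation of a reading: 0.5 percentage points)

* the flasks put in order of amount of target, in percent of the substrate charged, best first, at 6.0 h (dusk / midnight / noon / dawn)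
* the amount of target, in percent of the substrate charged of the flask you put first, at 6.0 h
* the amount of target, in percent of the substrate charged of the flask you put last, at 6.0 h

The number is the exposure θ: a pseudo-first-order constant k multiplied by the hours. Then e^−θ is the part of substrate left, and if substrate became nothing but target, the rest is target. Red's last reading, scaled by the root of [substrate] × loading, predicted 0.00454 h⁻¹ for teal, which read 0.00469 h⁻¹, so I folded the charges in that way. At 0.40 M, red then gave 0.00324 h⁻¹ and blue 0.0507 h⁻¹, an apparent activation energy of 112 kJ mol⁻¹.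

The exposure of dawn at 6.0 h came to 0.0348, of midnight to 0.304, of noon to 0.504 and of dusk to 2.12. I reckoned target at 3.42 %, 26.2 %, 39.6 % and 88.0 %. One k replaces a curve by its mean. Blue's k read 0.0622 h⁻¹ first and 0.0596 h⁻¹ last, but blue's exposure ended at 0.596, so dusk lay further out than blue's last reading.

The forecast gave dusk > noon > midnight > dawn, with 78 % for dusk and 3.5 % for dawn, lower than mine for dusk, citing “initiator burnout cutting the integral”.

The flasks gave dusk > noon > midnight > dawn: 80.9 %, 39.4 %, 26.6 % and 3.56 %.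

    initiator → 2 initiating radical (k = 0.0770 h⁻¹, Ea = 123 kJ mol⁻¹)
    substrate + initiating radical → capped initiator + first chain carrier (k = 83800 M⁻¹ s⁻¹, Ea = 9.00 kJ mol⁻¹)
    coupling partner + first chain carrier ⇌ target + second chain carrier (K = 0.698, k = 3.22 × 10⁶ M⁻¹ h⁻¹, Ea = 58.0 kJ mol⁻¹, ΔH = −8.00 kJ mol⁻¹)
    substrate + second chain carrier → by-product + first chain carrier (k = 4.16 × 10⁶ M⁻¹ h⁻¹, Ea = 56.0 kJ mol⁻¹)
    2 second chain carrier → ended chains (k = 6.00 × 10⁶ M⁻¹ s⁻¹, Ea = 10.0 kJ mol⁻¹)
    substrate + target → side product (k = 0.0861 M⁻¹ h⁻¹, Ea = 104 kJ mol⁻¹)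
    (constants at 110 °C)

Dusk had not come to rest at 6.0 h: it held 12 % substrate, where e^−θ gives 12.0 %, beside 80.9 % target and 7.11 % side product. By 60.0 h its substrate stood at 0 %, its target at 90.6 % and its side product at 9.44 %. Dawn still held 96 % substrate at 6.0 h: ten times its exposure is 0.348, which reckons 29.4 %, and dawn gave 29.6 % at 60.0 h.

For dawn left until 15 h, the exposure scales with the hours to 0.0870, which reckons 8.33 % target. That flask gave 8.62 %.

(All runs were generated by integration on assumed constants, noise included.)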